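Slowness is what I read first: in the south run X has reached 18.0% at 3.00 d, with solid J at 74.5%, so I read the runs for a rate.

| flask | J | Z | L | remark | time |
|---|---|---|---|---|---|
| south | 0.39 M | 1.1 equiv | 0.039 M | run made earlier |  |
| west | 0.39 M | 1.8 equiv | 0.039 M | run made earlier |  |
| north | 0.20 M | 0.80 equiv | 0.039 M | run made earlier |  |
| flask | 0.39 M | 0.800 equiv | 0.0390 M |  | 3.0 d |

| run | time / d | J / % | D / % | X / % |
|---|---|---|---|---|
| south | 0.208 | 96.7 | 0.6 | 0.2 |
| south | 0.625 | 92.8 | 0.3 | 2.7 |
| south | 1.04 | 89.7 | 0.5 | 6.7 |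
| south | 1.67 | 84.8 | 1.5 | 9.0 |
| south | 2.50 | 78.7 | 0.3 | 15.3 |
| south | 3.00 | 74.5 | 1.2 | 18.0 |
| west | 0.500 | 93.7 | 0.1 | 3.7 |
| west | 1.04 | 89.2 | 0 | 7.7 |
| west | 1.67 | 82.4 | 0 | 13.2 |
| west | 2.08 | 78.0 | 0 | 17.0 |
| west | 2.50 | 74.2 | 1.0 | 20.7 |
| west | 3.00 | 70.3 | 0.6 | 25.4 |
| north | 0.250 | 93.9 | 0 | 0.7 |
| north | 0.833 | 87.0 | 0.5 | 3.4 |
| north | 1.25 | 82.1 | 1.0 | 5.1 |
| north | 2.00 | 75.8 | 1.0 | 8.6 |
| north | 3.00 | 68.1 | 0.4 | 13.4 |

(each reading ± 0.5 percentage points)

- solid, in amounts per volume of the solution: J
- at the start none of J is in solution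

- amount of J at 3.0 d, in percent of the J charged (only what is still solid)
- amount of D at 3.0 d, in percent of the J charged
- amount of X at 3.0 d, in percent of the J charged

Each X takes two Z, so over a steady climb the mean c_Z is the charge of Z less the c_X made. The south run then gives 0.0652 d⁻¹. I call this κ, the c_X made per mean c_Z and per unit of time, and treat it as a pseudo-first-order constant in Z.

Now the settings, one at a time. By hand, less J should leave κ as it is while solid remains; the north run, which has less J and also fewer equivalents of Z than the south run, reads 0.0671 d⁻¹, close to it. More Z should raise c_X in step, but the west run reads a lower 0.0548 d⁻¹, so I stay with the south value, as this flask holds fewer equivalents of Z than the south run. L is the same in each run, so I can read nothing about it.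

For the flask I iterate from 0.312 M of Z. The first round gives 0.0610 M of X, or 15.7%. Putting that back into the mean c_Z gives 0.0491 M, and once more 0.0514 M, so I commit to 13.2% of X.

The forecast says 77% of J, 0.6% of D and 15.2% of X, which is more X than mine, holding that “D stays around 0.5%, so it is a short-lived intermediate”.

The flask gives 78.1% of J, 0.558% of D and 13.7% of X, and each figure of the forecast stands within its margin.

    D + L → Q (k = 0.0570 L mol⁻¹ min⁻¹)
    J ⇌ E, rate k2*(cs2 - [E]) while solid is left; crystals form when [E] > cs2 (solubility = 25.0 mM, k = 0.00170 min⁻¹)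
    E + Z → D (k = 0.00490 L mol⁻¹ min⁻¹)
    Z + D → X (k = 0.0280 L mol⁻¹ min⁻¹)

With the other concentrations as charged, E has a half-life of 0.31 d by its step to D, and the step from J to E taken by itself halves the gap to saturation in 0.283 d, a time of like size. In the flask at 3.00 d c_E stands at 0.0159 M, below its saturation of 25 mM, and E is made 1.05 times as fast as it is used up, each step taken net.

In the neighbour flask with a quarter of the J, 0.098 M, and the same equivalents and loadings, κ gives 13.2% of X after the same rounds. The computed neighbour holds 10.6% of X beside 11.9% of Q.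

Readings and results are calculated with constants of no real substance, noise included.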